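The dimethoxybenzo ring (fusion carbons C4a and C8a) is joined to the chain C1–C4 only through two ortho bonds, C4–C4a and C1–C8a, and C8a lies para to a methoxy group. Here C1 carries the guaiacyl ring, C2 the CH2OH, C3 the CHO, and C4 is the vinylic CH. One operation makes both bonds: Heck–Matsuda arylation of an α-methylene-γ-butyrolactone with 3,4-dimethoxybenzenediazonium tetrafluoroborate forms C4–C4a, and the HBF4 released ionises the para-oxygenated benzylic carbinol at C1, which closes onto C8a trans to C2. The precursor is a small lactone whose only lasting stereocentre, C2, comes from a chromium-catalysed asymmetric allylation; its carbonyl is the latent aldehyde.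

Key step: step 3

Assumption: 3-(bromomethyl)furan-2(5H)-one (4) is taken as a catalogue building block. The carbinol configuration in 5–8 is drawn for the expected anti adduct and is erased in step 3.

Step 1
Reactants: 1 3,4-dimethoxyaniline
Product: 2 3,4-dimethoxybenzenediazonium tetrafluoroborate
Conditions: NaNO2, aq. HBF4, 0 °C
Reagents that add atoms: sodium nitrite [Na+].[O-]N=O; tetrafluoroboric acid [H+].F[B-](F)(F)F
Why: Standard diazotisation of an electron-rich aniline, whose tetrafluoroborate salt should precipitate and keep when cold.

Step 2
Reactants: 3 4-acetoxy-3-methoxybenzaldehyde; 4 3-(bromomethyl)furan-2(5H)-one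
Product: 6 (R)-4-[(S)-(4-acetoxy-3-methoxyphenyl)(hydroxy)methyl]-3-methylenedihydrofuran-2(3H)-one, via trimethylsilyl ether 5 (not isolated)
Conditions: CrCl2 (10 mol %), chiral 1,8-bis(oxazolinyl)carbazole ligand (12 mol %, the enantiomer that gives Si-face addition), Mn powder, Me3SiCl, iPr2NEt (cat.), THF, 25 °C; then 1 M HCl
Reagents that add atoms: none
Why: In this catalytic asymmetric Nozaki–Hiyama–Kishi-type 2-(alkoxycarbonyl)allylation, the allylchromium species from 4 should add through its ring carbon in a closed chair transition state (anti) to the ligand-selected Si face of 3, setting lactone C4 (future C2) as R and the carbinol as S; Me3SiCl turns the catalyst over as silyl ether 5, and the minor syn adduct is removed by chromatography because only C2 is carried forward.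

Step 3
Reactants: 6 (R)-4-[(S)-(4-acetoxy-3-methoxyphenyl)(hydroxy)methyl]-3-methylenedihydrofuran-2(3H)-one; 2 3,4-dimethoxybenzenediazonium tetrafluoroborate
Product: 9 (3aR,4S)-4-(4-hydroxy-3-methoxyphenyl)-6,7-dimethoxy-3a,4-dihydronaphtho[2,3-c]furan-1(3H)-one, via arylidene lactone acetate 7 (not isolated), via arylidene lactone phenol 8 (not isolated)
Conditions: Pd(OAc)2 (5 mol %), MeOH, 25 °C; then 60 °C in the same flask (HBF4 released in situ)
Reagents that add atoms: none
Why: Zerovalent palladium formed from Pd(OAc)2 in methanol adds oxidatively to 2, the cationic aryl–palladium inserts into the exocyclic methylene of 6 with the aryl group going to the CH2 terminus (C4–C4a), and syn β-hydride elimination of a benzylic hydrogen should give the (E)-arylidene lactone 7 and one equivalent of HBF4; on warming, this acid methanolyses the aryl acetate (8) and ionises the benzylic carbinol to a protonated para-quinone methide, which the newly attached dimethoxyphenyl ring captures at its ortho carbon para to the 3-methoxy group (C1–C8a). The closest known reactions are the Heck–Matsuda arylation of α-methylene-γ-butyrolactones and the acid-mediated cyclisation of hydroxymatairesinol-type benzylic alcohols to conidendrin-type aryltetralin lactones. The six-membered carbocycle closes by 6-exo-trig Friedel–Crafts attack of C8a on the exocyclic quinone methide carbon C1. C1 is the only new stereocentre and is set by C2: with the lactone holding the C2–CH2O bond pseudo-equatorial, the planar cation should react in the rotamer in which the guaiacyl group eclipses the small C2–H, giving the 1,2-trans product, while the carbinol configuration of 6 is erased. The step needs β-hydride elimination toward the benzylic CH2 and not toward C2–H, which conjugation with the aryl ring and the base-free medium favour, and E geometry (aryl trans to the carbonyl, cis to C2), which syn insertion followed by syn elimination delivers, so that the only arene within reach of the cation is the intramolecular one.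

Step 4
Reactants: 9 (3aR,4S)-4-(4-hydroxy-3-methoxyphenyl)-6,7-dimethoxy-3a,4-dihydronaphtho[2,3-c]furan-1(3H)-one
Product: 11 (1S,2R)-1-(4-hydroxy-3-methoxyphenyl)-2-(hydroxymethyl)-6,7-dimethoxy-1,2-dihydronaphthalene-3-carbaldehyde (CNP0485134.1), via lactol 10 (not isolated)
Conditions: iBu2AlH (2.3 equiv), CH2Cl2, −78 °C; aq. potassium sodium tartrate
Reagents that add atoms: none
Why: Half-reduction of a γ-lactone with diisobutylaluminium hydride, in which the aluminium hemiacetal should persist at −78 °C and on work-up give lactol 10, which opens to the conjugated hydroxy enal 11; the first equivalent of hydride is spent on the phenol and no stereocentre is touched.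

Compound list
1 | 3,4-dimethoxyaniline | COc1ccc(N)cc1OC | starting material
2 | 3,4-dimethoxybenzenediazonium tetrafluoroborate | COc1ccc([N+]#N)cc1OC.F[B-](F)(F)F | intermediate
3 | 4-acetoxy-3-methoxybenzaldehyde | CC(=O)Oc1ccc(C=O)cc1OC | starting material
4 | 3-(bromomethyl)furan-2(5H)-one | BrCC1=CCOC1=O | starting material
5 | (R)-4-[(S)-(4-acetoxy-3-methoxyphenyl)(trimethylsilyloxy)methyl]-3-methylenedihydrofuran-2(3H)-one | C=C1C(=O)OC[C@@H]1[C@H](O[Si](C)(C)C)c1ccc(OC(C)=O)c(OC)c1 | intermediate
6 | (R)-4-[(S)-(4-acetoxy-3-methoxyphenyl)(hydroxy)methyl]-3-methylenedihydrofuran-2(3H)-one | C=C1C(=O)OC[C@@H]1[C@H](O)c1ccc(OC(C)=O)c(OC)c1 | intermediate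
7 | (R)-4-[(S)-(4-acetoxy-3-methoxyphenyl)(hydroxy)methyl]-3-[(E)-3,4-dimethoxybenzylidene]dihydrofuran-2(3H)-one | COc1ccc(/C=C2/C(=O)OC[C@@H]2[C@H](O)c2ccc(OC(C)=O)c(OC)c2)cc1OC | intermediate
8 | (R)-4-[(S)-hydroxy(4-hydroxy-3-methoxyphenyl)methyl]-3-[(E)-3,4-dimethoxybenzylidene]dihydrofuran-2(3H)-one | COc1ccc(/C=C2/C(=O)OC[C@@H]2[C@H](O)c2ccc(O)c(OC)c2)cc1OC | intermediate
9 | (3aR,4S)-4-(4-hydroxy-3-methoxyphenyl)-6,7-dimethoxy-3a,4-dihydronaphtho[2,3-c]furan-1(3H)-one | COc1cc([C@H]2c3cc(OC)c(OC)cc3C=C3C(=O)OC[C@H]23)ccc1O | intermediate
10 | (3aR,4S)-4-(4-hydroxy-3-methoxyphenyl)-6,7-dimethoxy-1,3,3a,4-tetrahydronaphtho[2,3-c]furan-1-ol (both anomers) | COc1cc([C@H]2c3cc(OC)c(OC)cc3C=C3C(O)OC[C@H]23)ccc1O | intermediate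
11 | (1S,2R)-1-(4-hydroxy-3-methoxyphenyl)-2-(hydroxymethyl)-6,7-dimethoxy-1,2-dihydronaphthalene-3-carbaldehyde | COc1cc([C@H]2c3cc(OC)c(OC)cc3C=C(C=O)[C@@H]2CO)ccc1O | target

Total step count: 4. Longest linear sequence: 3 steps (steps 2, 3 and 4); step 1 is a one-step side branch.

Steps most likely to fail

Step 3. The palladium hydride pathway may eliminate toward C2–H and into the lactone ring, which would erase the only stored stereocentre. The carbinol may also ionise before arylation and lose the C2 proton, and ring closure may lag in methanol. The fallback brings in the aryl group without a palladium hydride and separates the two bond formations. It sets out from 6: olefin cross-metathesis with 3,4-dimethoxystyrene (second-generation Hoveyda–Grubbs catalyst, CH2Cl2, 40 °C) should give the same arylidene lactone 7. Compound 7 is then treated in a second flask with methanolic HCl at 60 °C, which removes the acetate (8) and closes the ring, and the route is rejoined at 9. This fallback makes no compound outside the list (F0).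

Step 2. Facial selection at the aldehyde by the cyclic allylchromium species may be incomplete, or part of the reaction may leak through an open transition state to the syn adduct; either dilutes the optical purity of C2. The fallback moves the stereo-determining event to boron. It sets out from 4: Pd2(dba)3-catalysed allylic borylation with bis(pinacolato)diboron should give 3-[(4,4,5,5-tetramethyl-1,3,2-dioxaborolan-2-yl)methyl]furan-2(5H)-one F1. A chiral BINOL-derived phosphoric acid (TRIP type) then catalyses its allylboration of 3 through a closed chair transition state, giving the pinacol borate ester of 6 F2. Hydrolytic work-up rejoins the route at 6.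

Step 4. The aluminium hemiacetal may collapse before the quench, so that the liberated enal is reduced further, or conversion may stop short. The fallback gives up the half-reduction. It sets out from 9: excess iBu2AlH at 0 °C (or LiAlH4, THF) reduces the lactone fully to (1S,2R)-1-(4-hydroxy-3-methoxyphenyl)-2,3-bis(hydroxymethyl)-6,7-dimethoxy-1,2-dihydronaphthalene F3. MnO2 in CH2Cl2 then oxidises only the allylic primary alcohol and the route is rejoined at 11.

Further compounds
F0 | step 3 | none | none
F1 | step 2 | 3-[(4,4,5,5-tetramethyl-1,3,2-dioxaborolan-2-yl)methyl]furan-2(5H)-one | CC1(C)OB(CC2=CCOC2=O)OC1(C)C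
F2 | step 2 | pinacol borate ester of 6 | C=C1C(=O)OC[C@@H]1[C@H](OB1OC(C)(C)C(C)(C)O1)c1ccc(OC(C)=O)c(OC)c1
F3 | step 4 | (1S,2R)-1-(4-hydroxy-3-methoxyphenyl)-2,3-bis(hydroxymethyl)-6,7-dimethoxy-1,2-dihydronaphthalene | COc1cc([C@H]2c3cc(OC)c(OC)cc3C=C(CO)[C@@H]2CO)ccc1O
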